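The route hinges on cutting bond C4–C10 of the cyclobutane (ring C4–C5–C11–C10). C3, the substituent on C4, can be read as a former carboxyl carbon. The methylated quaternary corner C10 is linked through C9 to the bare methylene C8. With a C8=C9 alkene drawn in, this is a γ,δ-unsaturated acid, the signature of an ester-enolate [3,3] shift from an oxygen once held by C8. The precursor is bridged lactone 27, a 3-methylcyclohept-2-enol (carbocycle C5–C11) esterified at O8 by the acetic acid arm on C5. One operation contracts its eight-membered lactone ring to the cyclobutane, sets C10 and C4, and erases the C8 oxygen.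

Key step: step 19

Numbering (target numbering, used for all compounds):
- C1 is the ketone carbon and C2=C3 the enone alkene, with the methyl on C3.
- C4 and C11 are the cyclobutane CH groups on C3 and C1.
- C5 is the cyclobutane CH on quaternary C6, and C7 is the secondary carbinol carbon.
- C8 and C9 are the methylenes, and C10 is the methyl-bearing cyclobutane carbon.
- C12 is the CH2O on C6, and On is the oxygen on Cn.
- The target is 4R,5S,6R,7S,10R,11R.

Assumption: the sense of induction in step 5 cannot be predicted with certainty for diol 6. The ligand enantiomer that gives 7 is meant, and a correlation settles the choice.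

Step 1
Reactants: 1 1,1,1-tris(hydroxymethyl)ethane
Product: 2 (2,2,5-trimethyl-1,3-dioxan-5-yl)methanol
Conditions: Me2C(OMe)2, p-TsOH·H2O (cat.), acetone, rt
Reagents that add atoms: 2,2-dimethoxypropane, COC(C)(C)OC
Why: Acid-catalysed transketalisation closes the unstrained 1,3-dioxane on two of the three equivalent hydroxymethyl groups and leaves the third free, so no selectivity or stereochemical issue arises.

Step 2
Reactants: 2 (2,2,5-trimethyl-1,3-dioxan-5-yl)methanol
Product: 3 2,2,5-trimethyl-1,3-dioxane-5-carbaldehyde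
Conditions: Dess–Martin periodinane, CH2Cl2, rt
Reagents that add atoms: none
Why: Dess–Martin oxidation takes the neopentyl primary alcohol to the aldehyde under near-neutral conditions that spare the ketal, and the product has no α-hydrogen to enolise.

Step 3
Reactants: 3 2,2,5-trimethyl-1,3-dioxane-5-carbaldehyde; 4 tert-butyl 2-(diethoxyphosphoryl)acetate
Product: 5 tert-butyl (E)-3-(2,2,5-trimethyl-1,3-dioxan-5-yl)prop-2-enoate
Conditions: 4, NaH, THF, 0 °C; then 3, 0 °C → rt
Reagents that add atoms: tert-butyl 2-(diethoxyphosphoryl)acetate (4), CCOP(=O)(CC(=O)OC(C)(C)C)OCC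
Why: Horner–Wadsworth–Emmons olefination with the stabilised phosphonate anion builds C5=C4–C3 and gives the E-enoate because the bulky quaternary substituent and the ester end up trans in the favoured oxaphosphetane.

Step 4
Reactants: 5 tert-butyl (E)-3-(2,2,5-trimethyl-1,3-dioxan-5-yl)prop-2-enoate
Product: 6 tert-butyl (E)-5-hydroxy-4-(hydroxymethyl)-4-methylpent-2-enoate
Conditions: p-TsOH·H2O (cat.), MeOH, rt
Reagents that add atoms: none
Why: Acid-catalysed ketal exchange with the solvent frees the prochiral 1,3-diol, while the tert-butyl ester is inert to catalytic sulfonic acid at room temperature and the E-alkene keeps the hydroxyls away from the ester.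

Step 5
Reactants: 6 tert-butyl (E)-5-hydroxy-4-(hydroxymethyl)-4-methylpent-2-enoate
Product: 7 tert-butyl (2E,4S)-4-(benzoyloxymethyl)-5-hydroxy-4-methylpent-2-enoate
Conditions: PhCOCl, Et3N, CuCl2 (cat.), the appropriate enantiomer of 2,2'-(propane-2,2-diyl)bis(4-phenyl-4,5-dihydro-1,3-oxazole) (cat.), THF, 0 °C
Reagents that add atoms: benzoyl chloride, O=C(Cl)c1ccccc1
Why: Catalytic enantioselective desymmetrisation of a 2,2-disubstituted propane-1,3-diol by monobenzoylation, in which the diol chelates the chiral divalent copper bis(oxazoline) complex, only one enantiotopic hydroxyl is activated for acylation, and this choice (benzoate on the future C12 arm) creates the quaternary stereocentre C6.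

Step 6
Reactants: 7 tert-butyl (2E,4S)-4-(benzoyloxymethyl)-5-hydroxy-4-methylpent-2-enoate
Product: 8 tert-butyl (2E,4R)-4-(benzoyloxymethyl)-4-methyl-5-oxopent-2-enoate
Conditions: Dess–Martin periodinane, CH2Cl2, 0 °C → rt, directly after step 5
Reagents that add atoms: none
Why: Dess–Martin oxidation of the remaining primary alcohol, carried out at once so that 1,3-benzoyl migration cannot erode the enantiomeric purity, gives the C7 aldehyde in which C6 bears four different carbon groups and is configurationally fixed.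

Step 7
Reactants: 8 tert-butyl (2E,4R)-4-(benzoyloxymethyl)-4-methyl-5-oxopent-2-enoate; 9 allyl 4-methoxyphenyl ether
Product: 11 tert-butyl (2E,4R,5R,6R)-4-(benzoyloxymethyl)-5-hydroxy-6-(4-methoxyphenoxy)-4-methylocta-2,7-dienoate, via Z-alkoxyallylborane 10 (not isolated)
Conditions: 9, s-BuLi, THF, −78 °C; (−)-Ipc2BOMe; BF3·OEt2; 8, −78 °C; then HOCH2CH2NH2, rt
Reagents that add atoms: allyl 4-methoxyphenyl ether (9), C=CCOc1ccc(OC)cc1; (−)-B-methoxydiisopinocampheylborane, COB([C@@H]1C[C@@H]2C[C@H]([C@H]1C)C2(C)C)[C@@H]1C[C@@H]2C[C@H]([C@H]1C)C2(C)C (its boron and terpene groups are held by 10 only)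
Why: Brown γ-alkoxyallylboration, in which kinetic lithiation of 9 gives the chelated Z-allyl anion and hence Z-allylborane 10, whose closed chair transition state translates Z geometry into the syn C7/C8 relationship, while the isopinocampheyl groups derived from (+)-α-pinene direct attack to the Si face of the aldehyde (7R,8R) and override the weak bias of C6, enoate and benzoate being inert to the borane at low temperature.

Step 8
Reactants: 11 tert-butyl (2E,4R,5R,6R)-4-(benzoyloxymethyl)-5-hydroxy-6-(4-methoxyphenoxy)-4-methylocta-2,7-dienoate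
Product: 12 tert-butyl (2E,4R,5R,6R)-5-hydroxy-4-(hydroxymethyl)-6-(4-methoxyphenoxy)-4-methylocta-2,7-dienoate
Conditions: K2CO3 (cat.), MeOH, 0 °C
Reagents that add atoms: none
Why: Carbonate-catalysed transesterification removes the electrophilic benzoate, which would not survive the ester enolate formed in step 11, and the cold, weakly basic medium avoids retro-aldol cleavage of the C6–C7 bond.

Step 9
Reactants: 12 tert-butyl (2E,4R,5R,6R)-5-hydroxy-4-(hydroxymethyl)-6-(4-methoxyphenoxy)-4-methylocta-2,7-dienoate
Product: 13 tert-butyl (2E,4R,5R,6R)-5-hydroxy-6-(4-methoxyphenoxy)-4-methyl-4-(triethylsilyloxymethyl)octa-2,7-dienoate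
Conditions: Et3SiCl, imidazole, CH2Cl2, −20 °C
Reagents that add atoms: chlorotriethylsilane, CC[Si](Cl)(CC)CC
Why: Silylation under imidazole catalysis is governed by steric access, so the primary O12 hydroxyl reacts and the secondary O7 hydroxyl flanked by C6 and C8 stays free, the triethylsilyl group being chosen because mild acid removes it in step 13.

Step 10
Reactants: 13 tert-butyl (2E,4R,5R,6R)-5-hydroxy-6-(4-methoxyphenoxy)-4-methyl-4-(triethylsilyloxymethyl)octa-2,7-dienoate; 14 3-methylbut-2-enoyl chloride
Product: 15 tert-butyl (2E,4R,5R,6R)-6-(4-methoxyphenoxy)-4-methyl-5-(3-methylbut-2-enoyloxy)-4-(triethylsilyloxymethyl)octa-2,7-dienoate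
Conditions: 14, pyridine, DMAP (cat.), CH2Cl2, 0 → 40 °C
Reagents that add atoms: 3-methylbut-2-enoyl chloride (14), CC(C)=CC(=O)Cl
Why: Nucleophilic catalysis by DMAP (acyl transfer from the acid chloride) forces acylation of the hindered O7 hydroxyl and attaches C1, C11 and C10 as a tethered donor, and any deconjugated 3-methylbut-3-enoate formed gives the same dienolate in step 11.

Step 11
Reactants: 15 tert-butyl (2E,4R,5R,6R)-6-(4-methoxyphenoxy)-4-methyl-5-(3-methylbut-2-enoyloxy)-4-(triethylsilyloxymethyl)octa-2,7-dienoate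
Product: 18 tert-butyl 2-[(3R,4S,5R,6R)-6-[(1R)-1-(4-methoxyphenoxy)prop-2-enyl]-5-methyl-2-oxo-3-(prop-1-en-2-yl)-5-(triethylsilyloxymethyl)oxan-4-yl]acetate, via lithium dienolate 16 (not isolated), via cyclised lithium enolate 17 (not isolated)
Conditions: LiN(i-Pr)2, THF, −78 °C; AcOH, −78 °C
Reagents that add atoms: lithium diisopropylamide, [Li]N(C(C)C)C(C)C (its lithium is held by 16 and 17 only)
Why: Intramolecular Michael addition of an ester dienolate through its α-carbon, in which syn γ-deprotonation of the s-cis senecioate gives dienolate 16 with OLi cis to the isopropenyl group, the six-membered tether excludes γ-attack, and a chair transition state with the C8 side chain, the C6 methyl, the acceptor arm (C4) and the isopropenyl group all equatorial (only CH2OSiEt3 axial) sets C5 (S) and C11 (R) as the all-equatorial lactone, which is also the thermodynamically preferred isomer.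

Step 12
Reactants: 18 δ-lactone tert-butyl ester
Product: 19 tert-butyl (3S,4R,5R,6R)-5-hydroxy-3-[(2R)-1-hydroxy-3-methylbut-3-en-2-yl]-6-(4-methoxyphenoxy)-4-methyl-4-(triethylsilyloxymethyl)oct-7-enoate
Conditions: LiBH4, THF, 0 °C → rt
Reagents that add atoms: none
Why: Chemoselective hydride reduction, since LiBH4 opens the δ-lactone to the C1/O7 diol much faster than it attacks the bulky tert-butyl ester, which differentiates C1 from C3 without touching any stereocentre.

Step 13
Reactants: 19 C1/O7 diol with O12 silyl ether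
Product: 21 O7/O12 acetonide with free C1 hydroxyl (5S,6R,7R,8R,11R), via triol 20 (not isolated)
Conditions: camphorsulfonic acid (cat.), MeOH, rt; then Me2C(OMe)2, acetone, rt; aqueous work-up
Reagents that add atoms: 2,2-dimethoxypropane, COC(C)(C)OC
Why: Acid-catalysed methanolysis of the primary triethylsilyl ether is followed by transketalisation in the same flask, and because only O7 and O12 among the three hydroxyls of 20 are 1,3-related the six-membered acetonide (C8 and C5 substituents equatorial, C6 methyl axial) forms while any mixed ketal at O1 falls off on aqueous work-up.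

Step 14
Reactants: 21 O7/O12 acetonide with free C1 hydroxyl
Product: 22 acetonide diene with C1 tert-butyldimethylsilyl ether (5S,6R,7R,8R,11R)
Conditions: t-BuMe2SiCl, imidazole, DMF, rt
Reagents that add atoms: tert-butyldimethylsilyl chloride, CC(C)(C)[Si](C)(C)Cl
Why: Standard silylation of the only free (primary) hydroxyl masks C1 for the base and heat of the key step.

Step 15
Reactants: 22 acetonide diene with C1 silyl ether
Product: 23 O8-aryl cycloheptene tert-butyl ester (5S,6R,7R,8R,11R)
Conditions: second-generation Grubbs catalyst (cat.), CH2Cl2, 40 °C, dilute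
Reagents that add atoms: none
Why: Ring-closing olefin metathesis joins the C8 vinyl and C11 isopropenyl groups, held gauche as equatorial neighbours on the dioxane chair, into the cycloheptene with the trisubstituted C9=C10 bond, whose cis ring geometry is the only one a seven-membered ring allows.

Step 16
Reactants: 23 O8-aryl cycloheptene tert-butyl ester
Product: 24 C8 allylic alcohol tert-butyl ester (5S,6R,7R,8R,11R)
Conditions: (NH4)2Ce(NO3)6, MeCN–H2O, 0 °C, short contact
Reagents that add atoms: none
Why: Oxidative dearylation, in which tetravalent cerium oxidises the electron-rich 4-methoxyphenyl ether to a quinone-type cation that water hydrolyses, releases the O8 alcohol with retention because the C8–O bond is never broken, and the short cold reaction spares ketal and silyl ether.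

Step 17
Reactants: 24 C8 allylic alcohol tert-butyl ester
Product: 25 C8-hydroxy C3-carboxylic acid (5S,6R,7R,8R,11R)
Conditions: KOH, MeOH–THF–H2O, 60 °C; then aq KHSO4 to pH 4, 0 °C
Reagents that add atoms: potassium hydroxide, [K+].[OH-]
Why: Saponification by acyl–oxygen cleavage of the tert-butyl ester is slow but workable on heating because the acyl side is an unhindered CH2, there is no α-stereocentre to lose, and ketal, silyl ether and alkene are stable to hydroxide.

Step 18
Reactants: 25 C8-hydroxy C3-carboxylic acid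
Product: 27 bridged lactone (5S,6R,7R,8R,11R), via mixed anhydride 26 (not isolated)
Conditions: 2,4,6-Cl3C6H2COCl, Et3N, THF, rt; then slow addition to DMAP, toluene, 60 °C, high dilution
Reagents that add atoms: 2,4,6-trichlorobenzoyl chloride, O=C(Cl)c1c(Cl)cc(Cl)cc1Cl (its aroyl group is held by 26 only)
Why: Yamaguchi lactonisation, in which mixed anhydride 26 is attacked under DMAP catalysis and high dilution by O8, which sits on the same ring face as the C5 acetic acid arm, so the bridged lactone closes with retention at C8.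

Step 19
Reactants: 27 bridged lactone (5S,6R,7R,8R,11R)
Product: 30 endo-C4 carboxylic acid of the bicyclo[4.1.1]oct-8-ene (4R,5R,6R,7S,10S,11R), via silyl ketene acetal 28 (not isolated), via silyl ester 29 (not isolated)
Conditions: KN(SiMe3)2, t-BuMe2SiCl (present from the start), THF–DMPU, −78 °C → rt; solvent change to toluene, 110 °C; then THF–H2O–AcOH, rt
Reagents that add atoms: tert-butyldimethylsilyl chloride, CC(C)(C)[Si](C)(C)Cl (this silyl group is held by 28 and 29 only and is lost again on hydrolysis)
Why: KN(SiMe3)2 removes a C4 proton of 27 in the presence of the chlorosilane and the enolate is silylated on oxygen to ketene acetal 28, in which the ring allows only the geometry with C5 and the ring oxygen cis. On heating, the array C4=C3(OSi)–O–C8–C9=C10 undergoes a concerted suprafacial [3,3] shift (Ireland–Claisen rearrangement, used as the ring contraction known for unsaturated medium-ring lactones), C4–C10 forming while C8–O breaks. The eight-membered ring C3–O–C8–C9–C10–C11–C5–C4 thereby contracts to the cyclobutane C4–C5–C11–C10 by transannular bonding of the two ends of the diene array, through the boat transition state that the C6–C7 bridge enforces. C10 is set by chirality transfer, since C4 is tethered to the ring face that carries the C8 oxygen and can reach only that face of C9=C10, and C4 is set by the cis ketene acetal geometry and the boat, which leave the carboxyl on the side of C9 (endo, opposite to the target, repaired in step 22). The step needs O- rather than C-silylation, deprotonation at C4 only, and rearrangement in preference to ketene loss; these are secured by the internal quench with the hindered chlorosilane, by the absence of any other acidic C–H (C1 is an ether, O7/O12 a ketal that also ties C12 back from C4), and by the irreversible gain of the silyl ester carbonyl, which pays for the ring strain. Mild hydrolysis of 29 frees acid 30 without touching the primary silyl ether.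

Step 20
Reactants: 30 endo-C4 carboxylic acid of the bicyclo[4.1.1]oct-8-ene
Product: 31 saturated endo-C4 carboxylic acid (4R,5R,6R,7S,10S,11R)
Conditions: H2 (1 atm), Pd/C, EtOAc, rt
Reagents that add atoms: none
Why: Heterogeneous catalytic hydrogenation saturates the only C=C bond, the cis-disubstituted C8=C9 alkene, and creates no stereocentre.

Step 21
Reactants: 31 saturated endo-C4 carboxylic acid
Product: 32 endo-C4 methyl ketone (4R,5R,6R,7S,10S,11R)
Conditions: MeLi, Et2O, 0 °C → rt; inverse quench into cold aq NH4Cl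
Reagents that add atoms: methyllithium, [Li]C
Why: Addition of methyllithium to the lithium carboxylate stops at the dilithium gem-diolate, which collapses to the methyl ketone (C3 with its methyl group) only on the inverse quench, so over-addition is avoided.

Step 22
Reactants: 32 endo-C4 methyl ketone
Product: 33 exo-C4 methyl ketone (4S,5R,6R,7S,10S,11R)
Conditions: NaOMe, MeOH, 50 °C
Reagents that add atoms: none
Why: Base-mediated epimerisation through the exocyclic enolate moves the acetyl group from the congested endo position, where it is cis to both C6 and C9 and faces the four-carbon bridge, to the exo position required by the target, under thermodynamic control at C4.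

Step 23
Reactants: 33 exo-C4 methyl ketone
Product: 34 exo-C4 isopropenyl compound with C1 silyl ether (4R,5S,6R,7S,10R,11R)
Conditions: Ph3PCH3Br, KOt-Bu, THF, 0 → 50 °C
Reagents that add atoms: methyltriphenylphosphonium bromide, C[P+](c1ccccc1)(c1ccccc1)c1ccccc1.[Br-]
Why: Wittig methylenation converts the acetyl group into the isopropenyl group, and C4, already in its more stable configuration, is not endangered by the basic ylide.

Step 24
Reactants: 34 exo-C4 isopropenyl compound with C1 silyl ether
Product: 35 C1 primary alcohol (4R,5S,6R,7S,10R,11R)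
Conditions: Bu4NF, THF, rt
Reagents that add atoms: none
Why: Fluoride cleaves the silyl ether through the strong Si–F bond and leaves ketal and alkene untouched.

Step 25
Reactants: 35 C1 primary alcohol
Product: 36 C1 aldehyde (4R,5S,6R,7S,10R,11R)
Conditions: Dess–Martin periodinane, CH2Cl2, rt
Reagents that add atoms: none
Why: Dess–Martin oxidation gives the C1 aldehyde under non-basic conditions, so the exo configuration at C11 is retained.

Step 26
Reactants: 36 C1 aldehyde
Product: 37 C1 vinyl carbinol (both C1 epimers; 4R,5S,6R,7S,10R,11R)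
Conditions: CH2=CHMgBr, THF, −78 °C; aq NH4Cl
Reagents that add atoms: vinylmagnesium bromide, C=C[Mg]Br
Why: Grignard 1,2-addition installs C2, and the new carbinol centre at C1 forms as an epimer mixture that is irrelevant because it is oxidised in step 28.

Step 27
Reactants: 37 C1 vinyl carbinol
Product: 38 tetracyclic allylic alcohol (both C1 epimers; 4R,5S,6R,7S,10R,11R)
Conditions: second-generation Grubbs catalyst (cat.), toluene, 80 °C
Reagents that add atoms: none
Why: Ring-closing olefin metathesis of the vinyl and isopropenyl groups, which are held cis-1,3 on the exo face of the cyclobutane, closes the six-membered ring C11–C1–C2–C3–C4–C5 with the trisubstituted C2=C3 alkene and is driven by loss of ethene.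

Step 28
Reactants: 38 tetracyclic allylic alcohol
Product: 39 enone acetonide (4R,5S,6R,7S,10R,11R)
Conditions: Dess–Martin periodinane, CH2Cl2, rt
Reagents that add atoms: none
Why: Dess–Martin oxidation of the allylic alcohol merges both C1 epimers into the enone.

Step 29
Reactants: 39 enone acetonide
Product: 40 enone O7/O12 diol (4R,5S,6R,7S,10R,11R)
Conditions: 1 M aq HCl, THF, rt
Reagents that add atoms: none
Why: Acid-catalysed hydrolysis of the isopropylidene ketal frees O7 and O12, and the enone and the cyclobutane carry no acid-labile function.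

Step 30
Reactants: 40 enone O7/O12 diol; 41 angelic acid
Product: 43 CNP0240716.1 (O7,O12-bis-angelate; 4R,5S,6R,7S,10R,11R), via angelic mixed anhydride 42 (not isolated)
Conditions: 41, 2,4,6-Cl3C6H2COCl, Et3N, toluene, rt; then 40, 80 °C
Reagents that add atoms: angelic acid (41), C/C=C(/C)C(O)=O; 2,4,6-trichlorobenzoyl chloride, O=C(Cl)c1c(Cl)cc(Cl)cc1Cl (its aroyl group is held by 42 only)
Why: Yamaguchi-type esterification, in which the preformed mixed anhydride 42 acylates both hydroxyls on heating without a nucleophilic amine catalyst, conditions under which the Z-configured angelate does not isomerise to the tiglate.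

Compound list

1 | 1,1,1-tris(hydroxymethyl)ethane | CC(CO)(CO)CO | starting material
2 | (2,2,5-trimethyl-1,3-dioxan-5-yl)methanol | CC1(CO)COC(C)(C)OC1 | intermediate
3 | 2,2,5-trimethyl-1,3-dioxane-5-carbaldehyde | CC1(C=O)COC(C)(C)OC1 | intermediate
4 | tert-butyl 2-(diethoxyphosphoryl)acetate | CCOP(=O)(CC(=O)OC(C)(C)C)OCC | starting material
5 | tert-butyl (E)-3-(2,2,5-trimethyl-1,3-dioxan-5-yl)prop-2-enoate | CC1(/C=C/C(=O)OC(C)(C)C)COC(C)(C)OC1 | intermediate
6 | tert-butyl (E)-5-hydroxy-4-(hydroxymethyl)-4-methylpent-2-enoate | CC(CO)(CO)/C=C/C(=O)OC(C)(C)C | intermediate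
7 | tert-butyl (2E,4S)-4-(benzoyloxymethyl)-5-hydroxy-4-methylpent-2-enoate (benzoate on the C12 arm) | O=C(c1ccccc1)OC[C@@](CO)(C)/C=C/C(=O)OC(C)(C)C | intermediate
8 | tert-butyl (2E,4R)-4-(benzoyloxymethyl)-4-methyl-5-oxopent-2-enoate (C7 aldehyde) | O=C(c1ccccc1)OC[C@@](C=O)(C)/C=C/C(=O)OC(C)(C)C | intermediate
9 | allyl 4-methoxyphenyl ether | C=CCOc1ccc(OC)cc1 | starting material
10 | (Z)-3-(4-methoxyphenoxy)allyl-bis(isopinocampheyl)borane, terpene groups from (+)-α-pinene | COc1ccc(O/C=C\CB([C@@H]2C[C@@H]3C[C@H]([C@H]2C)C3(C)C)[C@@H]2C[C@@H]3C[C@H]([C@H]2C)C3(C)C)cc1 | intermediate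
11 | tert-butyl (2E,4R,5R,6R)-4-(benzoyloxymethyl)-5-hydroxy-6-(4-methoxyphenoxy)-4-methylocta-2,7-dienoate | C=C[C@@H](Oc1ccc(OC)cc1)[C@H](O)[C@@](C)(COC(=O)c1ccccc1)/C=C/C(=O)OC(C)(C)C | intermediate
12 | tert-butyl (2E,4R,5R,6R)-5-hydroxy-4-(hydroxymethyl)-6-(4-methoxyphenoxy)-4-methylocta-2,7-dienoate | C=C[C@@H](Oc1ccc(OC)cc1)[C@H](O)[C@@](C)(CO)/C=C/C(=O)OC(C)(C)C | intermediate
13 | tert-butyl (2E,4R,5R,6R)-5-hydroxy-6-(4-methoxyphenoxy)-4-methyl-4-(triethylsilyloxymethyl)octa-2,7-dienoate | C=C[C@@H](Oc1ccc(OC)cc1)[C@H](O)[C@@](C)(CO[Si](CC)(CC)CC)/C=C/C(=O)OC(C)(C)C | intermediate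
14 | 3-methylbut-2-enoyl chloride | CC(C)=CC(=O)Cl | starting material
15 | tert-butyl (2E,4R,5R,6R)-6-(4-methoxyphenoxy)-4-methyl-5-(3-methylbut-2-enoyloxy)-4-(triethylsilyloxymethyl)octa-2,7-dienoate | C=C[C@@H](Oc1ccc(OC)cc1)[C@H](OC(=O)C=C(C)C)[C@@](C)(CO[Si](CC)(CC)CC)/C=C/C(=O)OC(C)(C)C | intermediate
16 | lithium dienolate of 15 (OLi cis to the isopropenyl group) | C=C[C@@H](Oc1ccc(OC)cc1)[C@H](O/C(O[Li])=C/C(C)=C)[C@@](C)(CO[Si](CC)(CC)CC)/C=C/C(=O)OC(C)(C)C | intermediate
17 | cyclised δ-lactone as lithium enolate of its tert-butyl ester | O=C1O[C@@H]([C@H](Oc2ccc(OC)cc2)C=C)[C@@](C)(CO[Si](CC)(CC)CC)[C@@H](C=C(O[Li])OC(C)(C)C)[C@@H]1C(C)=C | intermediate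
18 | tert-butyl 2-[(3R,4S,5R,6R)-6-[(1R)-1-(4-methoxyphenoxy)prop-2-enyl]-5-methyl-2-oxo-3-(prop-1-en-2-yl)-5-(triethylsilyloxymethyl)oxan-4-yl]acetate (O7–C1 δ-lactone; 5S,6R,7R,8R,11R) | O=C1O[C@@H]([C@H](Oc2ccc(OC)cc2)C=C)[C@@](C)(CO[Si](CC)(CC)CC)[C@@H](CC(=O)OC(C)(C)C)[C@@H]1C(C)=C | intermediate
19 | tert-butyl (3S,4R,5R,6R)-5-hydroxy-3-[(2R)-1-hydroxy-3-methylbut-3-en-2-yl]-6-(4-methoxyphenoxy)-4-methyl-4-(triethylsilyloxymethyl)oct-7-enoate | C=C[C@@H](Oc1ccc(OC)cc1)[C@H](O)[C@@](C)(CO[Si](CC)(CC)CC)[C@@H](CC(=O)OC(C)(C)C)[C@@H](CO)C(C)=C | intermediate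
20 | O1,O7,O12 triol (19 without the silyl group) | C=C[C@@H](Oc1ccc(OC)cc1)[C@H](O)[C@@](C)(CO)[C@@H](CC(=O)OC(C)(C)C)[C@@H](CO)C(C)=C | intermediate
21 | O7/O12 acetonide (1,3-dioxane, C8 and C5 groups equatorial) with free C1 hydroxyl, O8 aryl ether, C3 tert-butyl ester; 5S,6R,7R,8R,11R | CC1(C)OC[C@@](C)([C@@H](CC(=O)OC(C)(C)C)[C@@H](CO)C(C)=C)[C@H]([C@H](Oc2ccc(OC)cc2)C=C)O1 | intermediate
22 | 21 as its C1 tert-butyldimethylsilyl ether | CC1(C)OC[C@@](C)([C@@H](CC(=O)OC(C)(C)C)[C@@H](CO[Si](C)(C)C(C)(C)C)C(C)=C)[C@H]([C@H](Oc2ccc(OC)cc2)C=C)O1 | intermediate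
23 | cycloheptene C5–C11 (C9=C10, methyl on C10) trans-fused to the dioxane; 4-methoxyphenoxy on C8, CH2CO2t-Bu on C5, CH2OSi on C11, these three groups cis; 5S,6R,7R,8R,11R | CC1(C)OC[C@@]2(C)[C@@H](CC(=O)OC(C)(C)C)[C@@H](CO[Si](C)(C)C(C)(C)C)C(C)=C[C@@H](Oc3ccc(OC)cc3)[C@@H]2O1 | intermediate
24 | 23 with free C8 hydroxyl | CC1(C)OC[C@@]2(C)[C@@H](CC(=O)OC(C)(C)C)[C@@H](CO[Si](C)(C)C(C)(C)C)C(C)=C[C@@H](O)[C@@H]2O1 | intermediate
25 | 24 as the free C3 carboxylic acid | CC1(C)OC[C@@]2(C)[C@@H](CC(=O)O)[C@@H](CO[Si](C)(C)C(C)(C)C)C(C)=C[C@@H](O)[C@@H]2O1 | intermediate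
26 | mixed 2,4,6-trichlorobenzoic anhydride of 25 | CC1(C)OC[C@@]2(C)[C@@H](CC(=O)OC(=O)c3c(Cl)cc(Cl)cc3Cl)[C@@H](CO[Si](C)(C)C(C)(C)C)C(C)=C[C@@H](O)[C@@H]2O1 | intermediate
27 | bridged lactone: O8 of the 3-methylcyclohept-2-enol acylated by the C4H2–C3 arm on C5; acetonide, C1 silyl ether; 5S,6R,7R,8R,11R | CC1(C)OC[C@@]2(C)[C@H]3CC(=O)O[C@H](C=C(C)[C@@H]3CO[Si](C)(C)C(C)(C)C)[C@@H]2O1 | intermediate
28 | O-silyl ketene acetal of 27 (C5 and ring oxygen cis on C4=C3) | CC1(C)OC[C@@]2(C)[C@H]3/C=C(/O[Si](C)(C)C(C)(C)C)O[C@H](C=C(C)[C@@H]3CO[Si](C)(C)C(C)(C)C)[C@@H]2O1 | intermediate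
29 | tert-butyldimethylsilyl ester of 30 | CC1(C)OC[C@@]2(C)[C@@H]3[C@@H](CO[Si](C)(C)C(C)(C)C)[C@@](C)([C@@H]3C(=O)O[Si](C)(C)C(C)(C)C)C=C[C@@H]2O1 | intermediate
30 | bicyclo[4.1.1]octene (bridgeheads C5, C10; bridges C6–C7–C8=C9, C4, C11) with endo CO2H on C4, exo CH2OSi on C11; 4R,5R,6R,7S,10S,11R | CC1(C)OC[C@@]2(C)[C@@H]3[C@@H](CO[Si](C)(C)C(C)(C)C)[C@@](C)([C@@H]3C(O)=O)C=C[C@@H]2O1 | intermediate
31 | 30 with C8–C9 saturated; 4R,5R,6R,7S,10S,11R | CC1(C)OC[C@@]2(C)[C@@H]3[C@@H](CO[Si](C)(C)C(C)(C)C)[C@@](C)([C@@H]3C(O)=O)CC[C@@H]2O1 | intermediate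
32 | endo-C4 acetyl compound; 4R,5R,6R,7S,10S,11R | CC1(C)OC[C@@]2(C)[C@@H]3[C@@H](CO[Si](C)(C)C(C)(C)C)[C@@](C)([C@@H]3C(C)=O)CC[C@@H]2O1 | intermediate
33 | exo-C4 acetyl compound; 4S,5R,6R,7S,10S,11R | CC1(C)OC[C@@]2(C)[C@@H]3[C@@H](CO[Si](C)(C)C(C)(C)C)[C@@](C)([C@H]3C(C)=O)CC[C@@H]2O1 | intermediate
34 | exo-C4 isopropenyl compound, C1 silyl ether; 4R,5S,6R,7S,10R,11R | CC1(C)OC[C@@]2(C)[C@@H]3[C@@H](CO[Si](C)(C)C(C)(C)C)[C@@](C)([C@H]3C(C)=C)CC[C@@H]2O1 | intermediate
35 | C1 primary alcohol | CC1(C)OC[C@@]2(C)[C@@H]3[C@@H](CO)[C@@](C)([C@H]3C(C)=C)CC[C@@H]2O1 | intermediate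
36 | C1 aldehyde | CC1(C)OC[C@@]2(C)[C@@H]3[C@@H](C=O)[C@@](C)([C@H]3C(C)=C)CC[C@@H]2O1 | intermediate
37 | C1 vinyl carbinol, both C1 epimers | CC1(C)OC[C@@]2(C)[C@@H]3[C@@H](C(O)C=C)[C@@](C)([C@H]3C(C)=C)CC[C@@H]2O1 | intermediate
38 | tetracyclic allylic alcohol (C1–OH, C2=C3), both C1 epimers | CC1(C)OC[C@@]2(C)[C@@H]3[C@H]4C(O)C=C(C)[C@@H]3[C@@]4(C)CC[C@@H]2O1 | intermediate
39 | enone acetonide; 4R,5S,6R,7S,10R,11R | CC1(C)OC[C@@]2(C)[C@@H]3[C@H]4C(=O)C=C(C)[C@@H]3[C@@]4(C)CC[C@@H]2O1 | intermediate
40 | enone O7/O12 diol; 4R,5S,6R,7S,10R,11R | OC[C@@]1(C)[C@@H]2[C@H]3C(=O)C=C(C)[C@@H]2[C@@]3(C)CC[C@@H]1O | intermediate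
41 | angelic acid, (Z)-2-methylbut-2-enoic acid | C/C=C(/C)C(O)=O | starting material
42 | angelic 2,4,6-trichlorobenzoic anhydride | C/C=C(/C)C(=O)OC(=O)c1c(Cl)cc(Cl)cc1Cl | intermediate
43 | CNP0240716.1, O7,O12-bis-angelate; 4R,5S,6R,7S,10R,11R | C/C=C(/C)C(=O)OC[C@@]1(C)[C@@H]2[C@H]3C(=O)C=C(C)[C@@H]2[C@@]3(C)CC[C@@H]1OC(=O)/C(C)=C\C | target

Total step count: 30. Longest linear sequence: 30 steps (1 → 43). Compounds 4, 9, 14 and 41 enter as purchased building blocks.

Steps most likely to fail

Step 19. The ketene acetal may not reach the strained boat geometry before it is consumed by competing processes. These are reprotonation to the lactone, C-silylation, and fragmentation to a ketene and the C8 alkoxide. The four-membered ring leaves the shift only a small driving force.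

The fallback is a decarboxylative Carroll variant.
- It sets out from 27. C-acetylation of the lithium enolate with 1-acetylimidazole gives the β-keto lactone F1.
- The dianion of F1 (two equivalents of LiN(i-Pr)2, THF, −78 → 65 °C) undergoes a charge-accelerated [3,3] shift to the β-keto acid F2.
- F2 loses carbon dioxide on warming in toluene to give the unsaturated methyl ketone F3. The bond formation is thus pulled by an irreversible gas loss, and the acetyl group arrives directly.
- Hydrogenation (H2, Pd/C) and equilibration with NaOMe in MeOH bring the material back to the route at 33.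

Step 11. Attack at the neopentyl β-carbon C5 may be slow. The dienolate could then expel the O7 alkoxide as a ketene, or proton transfer could move the isopropenyl double bond into conjugation. Facial control would be lost if the chair with the axial C8 side chain competes.

The fallback uses a stabilised donor under equilibrating conditions.
- It sets out from 13. Heating with 2,2,6-trimethyl-4H-1,3-dioxin-4-one in toluene (acylketene transfer, well suited to hindered alcohols) gives the acetoacetate F4.
- Cs2CO3 in MeCN triggers the intramolecular Michael addition of the soft enolate and should funnel the material into the all-equatorial β-keto lactone F5.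
- Chemoselective methylenation of the ketone with the non-basic Zn/CH2Br2/TiCl4 reagent turns acetyl into isopropenyl and returns to the route at 18.

Step 18. Closure needs both the O8 hydroxyl and the C5 arm in axial positions on a cycloheptene whose C6–C7 torsion is fixed by the trans-fused dioxane. Intermolecular acylation to oligomers, or ionisation of the activated allylic alcohol, may therefore win.

The fallback reverses the order of the two ring closures.
- It sets out from 22. Oxidative dearylation with (NH4)2Ce(NO3)6 gives the acyclic allylic alcohol F6.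
- Saponification gives the hydroxy acid F7.
- Activation as the mixed trichlorobenzoic anhydride F8 closes the unbridged seven-membered lactone F9.
- Ring-closing metathesis of the C8 vinyl and C11 isopropenyl groups of F9 with second-generation Grubbs catalyst then forms the carbocycle and returns to the route at 27.

Further compounds
F1 | step 19 | β-keto lactone, 27 acetylated at C4 (C4 enolisable) | CC1(C)OC[C@@]2(C)[C@H]3C(C(C)=O)C(=O)O[C@H](C=C(C)[C@@H]3CO[Si](C)(C)C(C)(C)C)[C@@H]2O1
F2 | step 19 | β-keto acid, bicyclo[4.1.1]octene with endo CO2H and exo acetyl on C4 | CC1(C)OC[C@@]2(C)[C@@H]3[C@@H](CO[Si](C)(C)C(C)(C)C)[C@@](C)([C@]3(C(C)=O)C(O)=O)C=C[C@@H]2O1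
F3 | step 19 | unsaturated C4 methyl ketone (C4 epimers) | CC1(C)OC[C@@]2(C)[C@@H]3[C@@H](CO[Si](C)(C)C(C)(C)C)[C@@](C)(C3C(C)=O)C=C[C@@H]2O1
F4 | step 11 | O7 acetoacetate of 13 | C=C[C@@H](Oc1ccc(OC)cc1)[C@H](OC(=O)CC(C)=O)[C@@](C)(CO[Si](CC)(CC)CC)/C=C/C(=O)OC(C)(C)C
F5 | step 11 | β-keto δ-lactone, 18 with acetyl in place of isopropenyl | O=C1O[C@@H]([C@H](Oc2ccc(OC)cc2)C=C)[C@@](C)(CO[Si](CC)(CC)CC)[C@@H](CC(=O)OC(C)(C)C)[C@@H]1C(C)=O
F6 | step 18 | 22 with free C8 hydroxyl | CC1(C)OC[C@@](C)([C@@H](CC(=O)OC(C)(C)C)[C@@H](CO[Si](C)(C)C(C)(C)C)C(C)=C)[C@H]([C@H](O)C=C)O1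
F7 | step 18 | F6 as the free C3 carboxylic acid | CC1(C)OC[C@@](C)([C@@H](CC(=O)O)[C@@H](CO[Si](C)(C)C(C)(C)C)C(C)=C)[C@H]([C@H](O)C=C)O1
F8 | step 18 | mixed 2,4,6-trichlorobenzoic anhydride of F7 | CC1(C)OC[C@@](C)([C@@H](CC(=O)OC(=O)c2c(Cl)cc(Cl)cc2Cl)[C@@H](CO[Si](C)(C)C(C)(C)C)C(C)=C)[C@H]([C@H](O)C=C)O1
F9 | step 18 | seven-membered O8–C3 lactone bearing the C8 vinyl group and the C11 side chain | CC1(C)OC[C@@]2(C)[C@H]([C@@H](CO[Si](C)(C)C(C)(C)C)C(C)=C)CC(=O)O[C@H](C=C)[C@@H]2O1
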